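**Plan**
- Cuts (drimane labels: ring A = C1–C5 and C10, ring B = C5–C10, C11 on C9, C15 on C10): the C11–O ester bond, then C9–C11, then C3–C4 of ring A (with a temporary C2 ester on the acceptor), then C10–C1 and C10–C15.
- Forward: ring B is the ring of (R)-carvone. C15 and the three-carbon acrylate arm C1–C3 are placed on C10, ring A is closed by a radical C3–C4 bond, the C2 ester is removed, C11 is added at the C9 ketone, and the caffeoyl unit is attached last.
- Enabling feature: C4 of ring A is a gem-dimethyl quaternary carbon bonded to the ring-fusion carbon C5, so it maps onto the isopropenyl carbon of carvone. One hydrogen atom added to its CH2 completes the second methyl and leaves a tertiary C4 radical that reaches C3.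
- Stereochemistry: C5 comes from (R)-carvone; C10 from alkylation anti to the isopropenyl group; C9 from hydroboration on the α face, opposite the axial C15 methyl; the E alkene from caffeic acid.

Key step: step 3

Remark: C6 of compound 3 and C2 of compounds 7–10 are epimer mixtures whose stereochemistry is erased later (steps 2 and 5), so their SMILES carry no descriptor at that atom; bicyclic compounds are described with drimane atom labels.

Step 1
Reactants: 1 (R)-(−)-carvone
Product: 3 (5R)-2,6-dimethyl-5-(prop-1-en-2-yl)cyclohex-2-en-1-one (6-methylcarvone; C6 epimer mixture), via carvone lithium dienolate 2 (not isolated)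
Conditions: LiN(i-Pr)2 (1.1 equiv), THF, −78 °C; MeI (1.5 equiv), −78 to 0 °C
Reagents that add atoms: iodomethane, CI
Why: Kinetic deprotonation at the α′ methylene gives the cross-conjugated lithium dienolate, and its SN2 methylation is a standard enolate alkylation of carvone; the new C6 center forms as an epimer mixture, which does not matter because it is planarised again in step 2.

Step 2
Reactants: 3 6-methylcarvone; 4 methyl 2-(bromomethyl)prop-2-enoate
Product: 6 methyl 2-{[(1S,6S)-1,3-dimethyl-2-oxo-6-(prop-1-en-2-yl)cyclohex-3-en-1-yl]methyl}prop-2-enoate (acrylate arm trans to isopropenyl; methyl cis), via 6-methylcarvone lithium dienolate 5 (not isolated)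
Conditions: LiN(i-Pr)2 (1.2 equiv), THF, −78 to −20 °C; DMPU, then 4 (1.3 equiv), −78 °C to rt
Reagents that add atoms: none
Why: Enolate alkylation with the activated allylic bromide (SN2 or SN2′ addition–elimination, both leading to the same product) should occur on the dienolate face anti to the neighbouring isopropenyl group, which places the acrylate arm trans to isopropenyl and so sets the quaternary center that becomes C10 with its methyl β.

Step 3
Reactants: 6 methyl 2-{[(1S,6S)-1,3-dimethyl-2-oxo-6-(prop-1-en-2-yl)cyclohex-3-en-1-yl]methyl}prop-2-enoate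
Product: 7 methyl (4aS,8aS)-4,4,7,8a-tetramethyl-8-oxo-1,2,3,4,4a,5,8,8a-octahydronaphthalene-2-carboxylate (methyl 9-oxo-11-nordrim-7-ene-2-carboxylate; trans-fused; C2 epimers)
Conditions: Fe(acac)3 (30 mol %), PhSiH3 (2.5 equiv), EtOH/ethylene glycol, 60 °C, dilute
Reagents that add atoms: none
Why: The trivalent iron hydride formed from Fe(acac)3, PhSiH3 and ethanol transfers a hydrogen atom to the CH2 of the electron-rich isopropenyl group, which completes the C4 gem-dimethyl unit and leaves a nucleophilic tertiary radical at C4; this radical adds to the unsubstituted terminus C3 of the electron-poor acrylate, forming C3–C4, and the α-ester radical at C2 is reduced by divalent iron and protonated by ethanol, which returns trivalent iron. The closest known reaction type is the iron hydride hydrogen-atom-transfer reductive coupling of an unactivated alkene with an acrylate, run here intramolecularly as a Giese cyclization. Ring A closes in the 6-endo-trig mode through a chair in which the C5 and C10 arms are both equatorial on ring B, so the trans ring fusion already fixed at C5 and C10 in 6 is carried over unchanged. The only new stereocenter is C2, set without control in the final protonation (the equatorial ester is the more stable epimer) and deleted in step 5. The step needs hydrogen-atom transfer to the isopropenyl group and not to the acrylate or the enone, which the higher reactivity of electron-rich 1,1-disubstituted alkenes toward the metal hydride should secure; it also needs 6-endo over 5-exo closure, which is secured because 5-exo attack would have to join two fully substituted carbons at the ester-bearing, polarity-mismatched C2 and would give an unstabilised primary radical.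

Step 4
Reactants: 7 methyl 9-oxo-11-nordrim-7-ene-2-carboxylate
Product: 9 (4aS,8aS)-4,4,7,8a-tetramethyl-8-oxo-1,2,3,4,4a,5,8,8a-octahydronaphthalene-2-carboxylic acid (C2 epimers), via lithium carboxylate 8 (not isolated)
Conditions: LiOH·H2O (3 equiv), THF/MeOH/H2O, rt; then 1 M HCl to pH 3
Reagents that add atoms: lithium hydroxide, [Li+].[OH-] (oxygen of the carboxyl OH; lithium only in intermediate 8)
Why: Saponification (BAc2) of an unhindered secondary methyl ester is routine and leaves the enone untouched, and any epimerisation at C2 is harmless.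

Step 5
Reactants: 9 9-oxo-11-nordrim-7-ene-2-carboxylic acid
Product: 11 (4aS,8aS)-2,5,5,8a-tetramethyl-4a,5,6,7,8,8a-hexahydronaphthalen-1(4H)-one (11-nordrim-7-en-9-one), via Barton ester 10 (not isolated)
Conditions: DCC (1.2 equiv), 1-hydroxypyridine-2(1H)-thione (1.2 equiv), DMAP (cat.), CH2Cl2, 0 °C to rt, dark; then t-BuSH (10 equiv), hν (W lamp), rt
Reagents that add atoms: 1-hydroxypyridine-2(1H)-thione, ON1C=CC=CC1=S (its atoms stay only in intermediate 10; product 11 gains hydrogen alone)
Why: Barton reductive decarboxylation: the thiohydroxamate ester fragments under light to CO2 and the secondary C2 radical, which should take hydrogen from the thiol much faster than it can add to the hindered enone, so the activating group and the C2 stereocenter are removed together.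

Step 6
Reactants: 11 11-nordrim-7-en-9-one
Product: 12 (4aS,8aS)-2,5,5,8a-tetramethyl-1-methylidene-1,4,4a,5,6,7,8,8a-octahydronaphthalene (drima-7,9(11)-diene)
Conditions: Cp2TiMe2 (3 equiv), toluene, 70 °C, dark
Reagents that add atoms: dimethyltitanocene Cp2TiMe2, [CH3-].[CH3-].[Ti+4].c1cc[cH-]c1.c1cc[cH-]c1 (supplies the CH2 carbon C11)
Why: Petasis methylenation: the titanium methylidene Cp2Ti=CH2 generated on heating is small, non-basic and strongly oxophilic, so it should convert the hindered conjugated C9 ketone into the exocyclic alkene without conjugate addition or alkene migration.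

Step 7
Reactants: 12 drima-7,9(11)-diene
Product: 14 (−)-drimenol [(1S,4aS,8aS)-2,5,5,8a-tetramethyl-1,4,4a,5,6,7,8,8a-octahydronaphthalen-1-yl]methanol, via B-alkyl-9-BBN adduct 13 (not isolated)
Conditions: 9-BBN (1.5 equiv, 0.5 M in THF), THF, 0 °C to rt; then 3 M NaOH, 30% H2O2, 0 °C to rt
Reagents that add atoms: 9-borabicyclo[3.3.1]nonane, B1C2CCCC1CCC2 (only in intermediate 13); hydrogen peroxide, OO (the C11 hydroxyl oxygen)
Why: Hydroboration–oxidation: the bulky borane should add only to the 1,1-disubstituted C9=C11 bond with boron on the terminal C11 and deliver hydrogen to C9 from the α face, opposite the axial C15 methyl on C10, which sets C9 (H α, CH2OH β), and oxidation with retention then gives the primary alcohol while the trisubstituted C7=C8 bond stays.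

Step 8
Reactants: 15 caffeic acid
Product: 17 (E)-3-[3,4-bis(tert-butyldimethylsilyloxy)phenyl]prop-2-enoic acid, via tris-TBS caffeate 16 (not isolated)
Conditions: TBSCl (3.5 equiv), imidazole (7 equiv), DMF, rt; then AcOH/THF/H2O, rt
Reagents that add atoms: tert-butyldimethylsilyl chloride, CC(C)(C)[Si](C)(C)Cl
Why: Exhaustive silylation of both phenols and the acid followed by selective hydrolysis of the far more labile silyl ester is a standard protection sequence for phenolic cinnamic acids and does not touch the E alkene.

Step 9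
Reactants: 14 (−)-drimenol; 17 (E)-3-[3,4-bis(tert-butyldimethylsilyloxy)phenyl]prop-2-enoic acid
Product: 18 drim-7-en-11-yl (E)-3-[3,4-bis(tert-butyldimethylsilyloxy)phenyl]prop-2-enoate
Conditions: DCC (1.3 equiv), DMAP (0.2 equiv), CH2Cl2, 0 °C to rt
Reagents that add atoms: none
Why: Steglich esterification (carbodiimide activation with DMAP acyl transfer) should acylate the hindered primary C11 alcohol under neutral conditions that preserve the silyl ethers, the E alkene and the C7=C8 bond.

Step 10
Reactants: 18 drim-7-en-11-yl (E)-3-[3,4-bis(tert-butyldimethylsilyloxy)phenyl]prop-2-enoate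
Product: 19 drim-7-en-11-yl caffeate, [(1S,4aS,8aS)-2,5,5,8a-tetramethyl-1,4,4a,5,6,7,8,8a-octahydronaphthalen-1-yl]methyl (E)-3-(3,4-dihydroxyphenyl)prop-2-enoate (CNP0265201.1)
Conditions: Bu4NF (2.5 equiv), AcOH (2.5 equiv), THF, 0 °C, argon
Reagents that add atoms: none
Why: Fluoride-mediated desilylation of aryl silyl ethers is fast at 0 °C, and the acetic acid buffer keeps the freed catechol protonated, so neither ester cleavage nor catechol oxidation should compete.

**Compound list**
1 | (R)-(−)-carvone, (5R)-2-methyl-5-(prop-1-en-2-yl)cyclohex-2-en-1-one | CC1=CC[C@H](CC1=O)C(C)=C | starting material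
2 | lithium (3R)-6-methyl-3-(prop-1-en-2-yl)cyclohexa-1,5-dien-1-olate (kinetic α′ dienolate of carvone) | CC1=CC[C@@H](C(C)=C)C=C1[O-].[Li+] | intermediate
3 | (5R)-2,6-dimethyl-5-(prop-1-en-2-yl)cyclohex-2-en-1-one (6-methylcarvone; C6 epimer mixture) | CC1=CC[C@@H](C(C)=C)C(C)C1=O | intermediate
4 | methyl 2-(bromomethyl)prop-2-enoate | C=C(CBr)C(=O)OC | starting material
5 | lithium (3S)-2,6-dimethyl-3-(prop-1-en-2-yl)cyclohexa-1,5-dien-1-olate (dienolate of 3) | CC1=CC[C@@H](C(C)=C)C(C)=C1[O-].[Li+] | intermediate
6 | methyl 2-{[(1S,6S)-1,3-dimethyl-2-oxo-6-(prop-1-en-2-yl)cyclohex-3-en-1-yl]methyl}prop-2-enoate | CC1=CC[C@@H](C(C)=C)[C@](C)(CC(=C)C(=O)OC)C1=O | intermediate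
7 | methyl (4aS,8aS)-4,4,7,8a-tetramethyl-8-oxo-1,2,3,4,4a,5,8,8a-octahydronaphthalene-2-carboxylate (C2 epimers) | CC1=CC[C@H]2C(C)(C)CC(C(=O)OC)C[C@]2(C)C1=O | intermediate
8 | lithium (4aS,8aS)-4,4,7,8a-tetramethyl-8-oxo-1,2,3,4,4a,5,8,8a-octahydronaphthalene-2-carboxylate (C2 epimers) | CC1=CC[C@H]2C(C)(C)CC(C(=O)[O-])C[C@]2(C)C1=O.[Li+] | intermediate
9 | (4aS,8aS)-4,4,7,8a-tetramethyl-8-oxo-1,2,3,4,4a,5,8,8a-octahydronaphthalene-2-carboxylic acid (C2 epimers) | CC1=CC[C@H]2C(C)(C)CC(C(=O)O)C[C@]2(C)C1=O | intermediate
10 | 2-thioxopyridin-1(2H)-yl (4aS,8aS)-4,4,7,8a-tetramethyl-8-oxo-1,2,3,4,4a,5,8,8a-octahydronaphthalene-2-carboxylate (Barton ester; C2 epimers) | CC1=CC[C@H]2C(C)(C)CC(C(=O)ON3C=CC=CC3=S)C[C@]2(C)C1=O | intermediate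
11 | (4aS,8aS)-2,5,5,8a-tetramethyl-4a,5,6,7,8,8a-hexahydronaphthalen-1(4H)-one (11-nordrim-7-en-9-one) | CC1=CC[C@H]2C(C)(C)CCC[C@]2(C)C1=O | intermediate
12 | (4aS,8aS)-2,5,5,8a-tetramethyl-1-methylidene-1,4,4a,5,6,7,8,8a-octahydronaphthalene (drima-7,9(11)-diene) | CC1=CC[C@H]2C(C)(C)CCC[C@]2(C)C1=C | intermediate
13 | 9-(drim-7-en-11-yl)-9-borabicyclo[3.3.1]nonane (C9 H α) | CC1=CC[C@H]2C(C)(C)CCC[C@]2(C)[C@H]1CB1C2CCCC1CCC2 | intermediate
14 | (−)-drimenol, [(1S,4aS,8aS)-2,5,5,8a-tetramethyl-1,4,4a,5,6,7,8,8a-octahydronaphthalen-1-yl]methanol | CC1=CC[C@H]2C(C)(C)CCC[C@]2(C)[C@H]1CO | intermediate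
15 | caffeic acid, (E)-3-(3,4-dihydroxyphenyl)prop-2-enoic acid | O=C(O)/C=C/c1ccc(O)c(O)c1 | starting material
16 | tert-butyldimethylsilyl (E)-3-[3,4-bis(tert-butyldimethylsilyloxy)phenyl]prop-2-enoate | CC(C)(C)[Si](C)(C)OC(=O)/C=C/c1ccc(O[Si](C)(C)C(C)(C)C)c(O[Si](C)(C)C(C)(C)C)c1 | intermediate
17 | (E)-3-[3,4-bis(tert-butyldimethylsilyloxy)phenyl]prop-2-enoic acid | O=C(O)/C=C/c1ccc(O[Si](C)(C)C(C)(C)C)c(O[Si](C)(C)C(C)(C)C)c1 | intermediate
18 | drim-7-en-11-yl (E)-3-[3,4-bis(tert-butyldimethylsilyloxy)phenyl]prop-2-enoate | CC1=CC[C@H]2C(C)(C)CCC[C@]2(C)[C@H]1COC(=O)/C=C/c1ccc(O[Si](C)(C)C(C)(C)C)c(O[Si](C)(C)C(C)(C)C)c1 | intermediate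
19 | drim-7-en-11-yl caffeate (CNP0265201.1) | CC1=CC[C@H]2C(C)(C)CCC[C@]2(C)[C@H]1COC(=O)/C=C/c1ccc(O)c(O)c1 | target

**Step count**
Total: 10 steps. Longest linear sequence: 9 steps from (R)-carvone (steps 1–7, 9 and 10); step 8 is the one-step side branch from caffeic acid.

**Steps most likely to fail**

Step 3. The iron hydride may transfer hydrogen to the acrylate, or the C4 radical may be reduced before it reaches C3, so that reduced open-chain material forms instead of ring A. The fallback sets out from 6 and returns at 7. HBr (1 equiv, AcOH/CH2Cl2, 0 °C) should add across the isopropenyl group in the Markovnikov sense, since the electron-poor acrylate and enone do not protonate under these conditions, to give methyl 2-{[(1S,6R)-6-(2-bromopropan-2-yl)-1,3-dimethyl-2-oxocyclohex-3-en-1-yl]methyl}prop-2-enoate F1. Slow addition of Bu3SnH with AIBN in toluene at 90 °C would then abstract bromine and generate the same tertiary C4 radical with no metal hydride present; 6-endo Giese closure and hydrogen transfer from tin deliver 7.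

Step 6. Methylidene transfer to the hindered conjugated C9 carbonyl, flanked by quaternary C10 and the C8 methyl, may be so slow that the titanium reagent decays before conversion is complete. The fallback sets out from 11 and returns at 12 by a two-stage Peterson olefination. Me3SiCH2Li with anhydrous CeCl3 (THF, −78 °C) should add 1,2 to the ketone from the α face to give (1S,4aS,8aS)-2,5,5,8a-tetramethyl-1-[(trimethylsilyl)methyl]-1,4,4a,5,6,7,8,8a-octahydronaphthalen-1-ol F2 (OH β, CH2SiMe3 α at C9). KH (THF, 0 °C to rt) then induces syn elimination of the silanolate, which can only involve the silyl-bearing carbon, and gives 12.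

Step 7. Hydroboration next to quaternary C10 may be slow, may lose facial selectivity at C9 (β-face addition would give the C9 epimer), or may go on to attack C7=C8 when forced. The fallback sets out from 11 and returns at 14. Dimethylsulfonium methylide (Me3S+ I−, n-BuLi, THF, 0 °C) should add to the C9 carbonyl from the α face and close to the alkenyl oxirane (1S,4aS,8aS)-2,5,5,8a-tetramethyl-4a,5,6,7,8,8a-hexahydro-4H-spiro[naphthalene-1,2'-oxirane] F3 (9,11-epoxydrim-7-ene with oxygen β and C11 α at C9). Formate hydrogenolysis (Pd2(dba)3·CHCl3 cat., n-Bu3P, HCO2H, Et3N, dioxane, rt) follows: zerovalent palladium opens the allylic C9–O bond with inversion, and the hydride formed from formate is passed from palladium to the more substituted allyl terminus C9 on the α face, which gives 14 with C7=C8 in place.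

**Further compounds**
F1 | step 3 | methyl 2-{[(1S,6R)-6-(2-bromopropan-2-yl)-1,3-dimethyl-2-oxocyclohex-3-en-1-yl]methyl}prop-2-enoate | CC1=CC[C@@H](C(C)(C)Br)[C@](C)(CC(=C)C(=O)OC)C1=O
F2 | step 6 | (1S,4aS,8aS)-2,5,5,8a-tetramethyl-1-[(trimethylsilyl)methyl]-1,4,4a,5,6,7,8,8a-octahydronaphthalen-1-ol | CC1=CC[C@H]2C(C)(C)CCC[C@]2(C)[C@]1(O)C[Si](C)(C)C
F3 | step 7 | (1S,4aS,8aS)-2,5,5,8a-tetramethyl-4a,5,6,7,8,8a-hexahydro-4H-spiro[naphthalene-1,2'-oxirane] | CC1=CC[C@H]2C(C)(C)CCC[C@]2(C)[C@]13CO3
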